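The earlier runs and the new flask come from a simulation for substances that don't exist; the scatter is artificial.

Two kinds of question stand below: which flask keeps the highest share of first product, and by how much.

| flask | substrate | reagent | remark | time |
|---|---|---|---|---|
| north-east | 20 mM | 40 mM | run made earlier |  |
| west | 20 mM | 60 mM | run made earlier |  |
| Thursday's | 20 mM (fed, over 4.0 min) | 40.0 mM | all else is in the flask from the start; the feed brings no volume worth counting | 10 min |
| Tuesday's | 20 mM | 40.0 mM | everything together at the start | 10 min |
| Sunday's | 20 mM | 40.0 mM (in portions, 2, over 4.0 min) | first portion at the start, last at 4.0 min | 10 min |
| Saturday's | 20 mM | 40.0 mM (fed, over 4.0 min) | all else is in the flask from the start; the feed brings no volume worth counting | 10 min |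

- north-east (time / min: first product / %, double product / %): 1.50: 78.3, 8.7; 3.00: 72.4, 18.5; 5.00: 64.5, 28.1; 6.00: 60.2, 32.2; 8.00: 54.4, 39.3; 10.0: 50.3, 43.8
- west (time / s: first product / %, double product / %): 10.0: 50.6, 1.3; 20.0: 70.1, 3.8; 30.0: 76.8, 5.8; 40.0: 80.3, 6.8; 50.0: 80.6, 9.5; 60.0: 79.3, 11.7

(each reading ± 0.5 percentage points)

1. the flask with the highest share of first product in first product plus double product ("all alike" if they lie within 1.5 percentage points) (Thursday's / Tuesday's / Sunday's / Saturday's / all alike)
2. share of first product in first product plus double product at the end, Thursday's
3. share of first product in first product plus double product at the end, Tuesday's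
4. share of first product in first product plus double product at the end, Sunday's
5. share of first product in first product plus double product at the end, Saturday's

- the numbers in the tables scatter by 0.5 percentage points (one standard deviation)

**Q: What happens first?** A: By 1.50 min the north-east run already holds 87.0 % of the charge as products, so I treat the first step as over early and ask what reagent it leaves free. I count fractions of the charge, and assume one reagent per first product and two per double product. So the free reagent fraction is 0.396 at 5.00 min and 0.310 at 10.0 min.

**Q: What do you carry forward?** A: The second-step clock: new double product per minute, divided by first product fraction and free reagent fraction. Between those readings it is 0.155 /min. Multiplied by the free reagent, it is a pseudo-first-order rate of loss of first product.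

**Q: Apply it to Sunday's.** A: If all substrate reacted, Sunday's first portion would leave a free fraction of 0. I take a mean of 0.250 up to 4.0 min, with first product at 78.3 %, which gives double product of 12.1 %. The north-east run reached that level earlier, so Sunday's runs behind it by 1.98 min. Its end therefore resembles the reading at 8.00 min, a share of 58.1 %. Tuesday's repeats the north-east run, at 53.5 %, which is lower. I leave the two feeds open.

**Q: The weak spot?** A: At 1.50 min, 13.0 % of the charge is in neither product, and my reckoning leaves it out.

The forecast named Sunday's, with 58.5 % for Thursday's, 53.5 % for Tuesday's, 62.5 % for Sunday's and 60.5 % for Saturday's, because “Starving the reagent early delays overreaction”, and its Sunday's figure stands above mine.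

Sunday's ends at 60.4 %, the highest share, against 57.6 % for Thursday's, 53.5 % for Tuesday's and 57.1 % for Saturday's.

    reagent + first product → double product + by-product (k = 0.0680 /M/s)
    substrate ⇌ dormant form (K = 2.80, k = 0.00540 /s)
    substrate + reagent → first product + by-product (k = 1.40 /M/s)

At 10.0 min, Sunday's first product is made more slowly than it is used up, at a ratio of 0.330. From 5.00 min to 10.0 min, the clock with mean fractions gives Sunday's 22 percentage points of new double product, against 22 points found. Over the same span, it gives Saturday's 20 points, against 20 points found.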